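Compound numbers 1–29 are those of the steps below. Atoms are numbered as in ent-kaurane. α is the face of ring A that carries C20, C19, C6 and the C1 acetoxy group in the target; β is the face of the C18 methyl, H5 and C9. TBS = tert-butyldimethylsilyl, TBDPS = tert-butyldiphenylsilyl.

## The problem

The target is a 6,7-seco-ent-kaurane of the spiro-lactone type. Ring A is joined through the spiro carbon C10 to a δ-lactone (C10–C20–O–C7(=O)–C8–C9). The lactone is cis-fused along C8–C9 to ring C (C8, C9, C11–C14), and C15–C16 bridges C8 and C13 into a bicyclo[3.2.1]octane that ends in an exo-methylene ketone (C15=O, C16=C17). Seven stereocentres must be set, three of them quaternary (C4, C10, C8), and they form a relay. C4 and C5 are vicinal and can be made together; C5 can then steer the adjacent C10; the spiro centre C10 sits beside C9 and can decide the face on which C8 and C9 are made. C13 follows from the geometry of the bridge and C1 from the chair of ring A. Three primary carbinol carbons on the α face (C19 as acetate, C6 free, C20 in the lactone) must be told apart from the outset. The enone is a strong Michael acceptor and has to come last, and once the acetates are present, enolate chemistry and strong nucleophiles are excluded. A free 1α-hydroxyl can attack C7 and move the lactone from O20 to O1, and a free C6 hydroxyl would add to any C9 acceptor in a five-membered oxa-Michael closure. The structure opens up because ring C shares exactly the C8–C9 bond with the lactone and C8 also carries the carbonyl carbon C15. An alkylidene lactone C8=C9 bearing C15 as an ester is therefore a doubly activated dienophile, butadiene supplies C11–C14, and the spiro centre next to C9 has two unlike flanks (the flat C1 carbonyl and the substituted C5).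

## Retrosynthesis

**Last operations.** Target 29 is the desilylation product of 28, and the enone of 28 comes from the allylic alcohol 27 by oxidation. This keeps the Michael acceptor out of every earlier step and leaves only a fluoride treatment after it.

**Ring D (C13–C16, then C15–C16).** In 27 the C13–C16 bond is cut to the enyne 25, in which a vinyl radical at C16 closes onto C13 of the ring C alkene. The competing cuts are a carbenoid route through a C12/C13/C16 cyclopropane and a C8–C15 enolate alkylation; both are weighed below. The radical closure is preferred because its regiochemistry is fixed by the 5-exo mode and it delivers C16=C17 directly. The forward step must trap the C12 radical promptly, and C13 is set because the two-atom tether on C8 can reach only one face. Cutting C15–C16 in 25 gives the aldehyde 24 and an ethynyl nucleophile; 24 is the reduced form of the C8 ester of 21.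

**C1.** Acetate 21 comes from ketone 19 by reduction and acetylation. This is done directly after the cycloaddition, where ring A is locked in one chair and only one ketone is present; later the C15 carbonyl would compete.

**Ring C, the key cut (C8–C14 and C9–C11).** Cycloadduct 19 is divided into the spiro alkylidene lactone 17 and buta-1,3-diene 18. This removes a ring, two bonds and two stereocentres at once and leaves a precursor whose only stereocentres are on ring A. The forward reaction must overcome the hindrance at C9 and select the lactone face flanked by C1.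

**Lactone (C8=C9 and O20–C7).** Lactone 17 is the cyclised form of the alkylidene malonate 15, made from the keto aldehyde 13 and diallyl malonate 14 by Knoevenagel condensation. Condensing first and freeing O20 afterwards avoids a 2-formyl-2-(hydroxymethyl) ketone that could lose formaldehyde by retro-aldol cleavage.

**C10 (C9–C10).** Aldehyde 13 comes from the hydroxymethyl ketone 12, and 12 from hydroxymethylation of the tetrasubstituted silyl enol ether 11. C20 is already on C10, so the only question is the face: the incoming carbon must arrive anti to the C6 arm and become C9.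

**Ring A (C4–C5 and C2–C3).** Enol ether 11 is the reduced and acetylated form of aldehyde 9, the cycloadduct of the 2-silyloxydiene 7 and methacrolein 8. The cut is attractive because it produces the quaternary C4 with its methyl and C19, the C5 stereocentre, the C1 oxygen and a regiodefined C1=C10 enol ether in one catalytic enantioselective step.

**Diene (C1–C10).** Diene 7 is the silyl enol ether of enone 6, made by Stille acylation of stannane 4 with acetyl chloride 5. Stannane 4 comes from but-2-yne-1,4-diol 1 by syn hydrostannylation to 2 and stepwise silylation through 3. The syn addition to a symmetrical alkyne fixes the alkene geometry without any regiochemical question, and the tin atom then differentiates O6 from O20.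

## Roads not taken

**Alternative 1:** ring D closed by a lactone enolate on a π-allyl. The cut is C8–C15. In the forward step zerovalent palladium ionises the allylic carbonate of A2, and the lactone enolate at C8 attacks a CH2 terminus of the π-allyl (Tsuji–Trost allylation) to give A1, closing ring D with the quaternary C8 and leaving C16=C17 in place.
- Merits: one catalytic, tin-free step makes the hardest quaternary centre and the exocyclic alkene together, and no C15 epimers arise.
- Weak points: a lactone enolate is a non-stabilised nucleophile for π-allyl chemistry and must form a quaternary centre across a 1,3-diaxial gap, with proton transfer and O-allylation competing. A2 needs C9 and C13 set independently in a 1,4 relationship, with no ring-forming step that links them. Enolate chemistry forbids acetates, so A1 carries silyl and PMB ethers and C15 is a methylene; allylic oxidation at C15, oxidation to the enone and exchange of three protecting groups remain.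
- Comparison: for ring D alone this road is the more elegant. The chosen plan sets against it a cycloaddition that gives ring C with C8 and C9 in one step, and a C15 that never needs allylic oxidation.

**Alternative 2:** a cyclopropane as a temporary bridge. The cuts are C13–C16 and a sacrificial C12–C16 bond. A rhodium carbenoid generated from the diazoketone A4 adds to C12=C13 and gives the cyclopropyl ketone A3 (tricyclo[3.2.1.0(2,7)]octan-6-one core); reductive opening and α-methylenation would follow.
- Merits: A4 is one operation from an acid of type 22, C15 stays at the ketone level, the cyclopropanation is dependable, and the enone is reached from the acid in four steps. That is the same count as the chosen endgame, without tin.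
- Weak point: the opening must cleave C12–C16 and not C13–C16. In this tricycle the two bonds lie at similar angles (roughly 60°) to the π axis of the C15 carbonyl, so reductive cleavage has no clear stereoelectronic bias and can give the bicyclo[2.2.2]octanone (atisane-type) skeleton instead.
- Comparison: this road is equal in length and cleaner in reagents. The chosen plan sets against it a ring closure whose regiochemistry is decided kinetically by the 5-exo mode; the carbenoid sequence is kept as the fallback for step 19.

**Alternative 3:** ring A by a citraconic anhydride cycloaddition. The cuts are C3–C4 and C5–C10. The 2-silyloxydiene ester A6 adds to citraconic anhydride A7 and gives A5, with C4, C5 and C10 set and C19, C6 and C20 all present as carboxyl carbons.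
- Merits: cheap components, three stereocentres in one step, and C20 already on C10 with the correct relative configuration.
- Weak points: A7 is a sluggish trisubstituted dienophile and A6 is an ester-deactivated diene. No reliable catalytic enantiocontrol exists for anhydride dienophiles, so a resolution would be needed. Three carboxyl-level carbons must then be reduced and told apart (C19 acetate, C6 free, C20 lactone oxygen), and ring C and ring D are still to be made.
- Comparison: this road is better in atom economy and in placing C20. The chosen ring A synthesis sets against it enantiocontrol by an established catalyst class and oxidation levels that need a single reduction. The two are compatible, since A5 could in principle feed the same key step.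

Key step: step 13

Assumption 1: the sense of induction in step 6 is taken from the accepted pre-transition-state model for 2-substituted acroleins on oxazaborolidinium catalysts (formyl C–H···O contact, s-trans enal, diene on the face away from the phenyl group), which predicts Si-face attack at C4 with the (R)-catalyst. If the sense were opposite, the (S)-catalyst would be used with no other change.

Assumption 2: the carbinol centre C15 in 25, 26 and 27 is formed as a mixture of epimers and is written without configuration; it is removed in step 20.

## Route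

Step 1
Reactants: 1 but-2-yne-1,4-diol
Product: 2 (E)-2-(tributylstannyl)but-2-ene-1,4-diol
Conditions: Bu3SnH, PdCl2(PPh3)2 (2 mol%), THF, 0 °C to rt
Reagents that add atoms: tributyltin hydride CCCC[SnH](CCCC)CCCC
Why: Palladium-catalysed hydrostannylation adds H and Sn syn across the symmetrical alkyne, so there is no regiochemical question and the two hydroxymethyl groups end up cis, the geometry needed later for an (E)-1-substituted diene.

Step 2
Reactants: 2 (E)-2-(tributylstannyl)but-2-ene-1,4-diol
Product: 3 (E)-4-[(tert-butyldiphenylsilyl)oxy]-2-(tributylstannyl)but-2-en-1-ol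
Conditions: TBDPSCl (1.0 equiv), imidazole, CH2Cl2, −20 to 0 °C
Reagents that add atoms: tert-butyl(chloro)diphenylsilane CC(C)(C)[Si](Cl)(c1ccccc1)c1ccccc1
Why: Selective silylation of a diol; the hydroxyl on the stannyl-bearing carbon is shielded by the geminal Bu3Sn group, so the bulky chlorosilane should take the distal hydroxyl, the future O6.

Step 3
Reactants: 3 (E)-4-[(tert-butyldiphenylsilyl)oxy]-2-(tributylstannyl)but-2-en-1-ol
Product: 4 (E)-1-[(tert-butyldimethylsilyl)oxy]-4-[(tert-butyldiphenylsilyl)oxy]-2-(tributylstannyl)but-2-ene
Conditions: TBSCl, imidazole, DMF, rt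
Reagents that add atoms: tert-butyl(chloro)dimethylsilane CC(C)(C)[Si](C)(C)Cl
Why: Routine silylation of the remaining hydroxyl (future O20) with the more acid-labile TBS group, which can later be removed in the presence of TBDPS.

Step 4
Reactants: 4 (E)-1-[(tert-butyldimethylsilyl)oxy]-4-[(tert-butyldiphenylsilyl)oxy]-2-(tributylstannyl)but-2-ene; 5 acetyl chloride
Product: 6 (E)-3-{[(tert-butyldimethylsilyl)oxy]methyl}-5-[(tert-butyldiphenylsilyl)oxy]pent-3-en-2-one
Conditions: PdCl2(PPh3)2 (5 mol%), ClCH2CH2Cl, 70 °C
Reagents that add atoms: none
Why: Stille acylation of an alkenylstannane with an acid chloride proceeds with retention of alkene geometry and forms the C1–C10 bond; the (E)-enone is also the thermodynamically preferred isomer.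

Step 5
Reactants: 6 (E)-3-{[(tert-butyldimethylsilyl)oxy]methyl}-5-[(tert-butyldiphenylsilyl)oxy]pent-3-en-2-one
Product: 7 (E)-2-[(tert-butyldimethylsilyl)oxy]-3-{[(tert-butyldimethylsilyl)oxy]methyl}-5-[(tert-butyldiphenylsilyl)oxy]penta-1,3-diene
Conditions: TBSOTf, Et3N, CH2Cl2, 0 °C
Reagents that add atoms: tert-butyldimethylsilyl trifluoromethanesulfonate CC(C)(C)[Si](C)(C)OS(=O)(=O)C(F)(F)F
Why: Soft enolisation of the methyl ketone with a silyl triflate and amine removes the kinetic acetyl proton and gives the cross-conjugated 2-silyloxydiene.

Step 6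
Reactants: 7 (E)-2-[(tert-butyldimethylsilyl)oxy]-3-{[(tert-butyldimethylsilyl)oxy]methyl}-5-[(tert-butyldiphenylsilyl)oxy]penta-1,3-diene; 8 methacrolein
Product: 9 ring A cycloadduct, 4-[(tert-butyldimethylsilyl)oxy]-3-{[(tert-butyldimethylsilyl)oxy]methyl}-2-{[(tert-butyldiphenylsilyl)oxy]methyl}-1-methylcyclohex-3-ene-1-carbaldehyde, formyl (C19) cis to the C6 arm, both α, methyl β (C4 R, C5 S)
Conditions: 8 (3 equiv), (R)-3,3-diphenyl-1-(2-methylphenyl)tetrahydro-1H,3H-pyrrolo[1,2-c][1,3,2]oxazaborole (15 mol%), HNTf2 (12 mol%), CH2Cl2, −78 °C
Reagents that add atoms: none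
Why: Enantioselective Diels–Alder reaction under chiral oxazaborolidinium catalysis, a reaction type established for methacrolein with 2-silyloxydienes. The silyloxy group ("para") and the C5 substituent ("ortho") both direct C4 to bond to C5, and the endo-formyl transition state places C19 cis to the (E)-C6 arm. The catalyst selects the Si face of C4, so both centres arise in the absolute configuration of the target.

Step 7
Reactants: 9 ring A cycloadduct aldehyde
Product: 10 the corresponding primary alcohol (C19 hydroxymethyl), silyl enol ether intact
Conditions: NaBH4, EtOH/THF, 0 °C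
Reagents that add atoms: none
Why: Borohydride reduces the neopentyl aldehyde and leaves the tetrasubstituted silyl enol ether and the silyl ethers untouched.

Step 8
Reactants: 10 primary alcohol
Product: 11 the C19 acetate, silyl enol ether C1(OTBS)=C10(CH2OTBS) intact
Conditions: Ac2O, pyridine, DMAP (cat.), CH2Cl2, rt
Reagents that add atoms: acetic anhydride CC(=O)OC(C)=O
Why: Routine acetylation installs the C19 acetate of the target while it is the only free hydroxyl in the molecule.

Step 9
Reactants: 11 C19 acetate silyl enol ether
Product: 12 hydroxymethyl ketone, 4-(acetoxymethyl)-2-{[(tert-butyldimethylsilyl)oxy]methyl}-3-{[(tert-butyldiphenylsilyl)oxy]methyl}-2-(hydroxymethyl)-4-methylcyclohexan-1-one, with C20 (CH2OTBS), the C6 arm and C19 on the α face and C9 (CH2OH) and methyl on the β face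
Conditions: aq. HCHO (37%), Yb(OTf)3 (20 mol%), THF, rt
Reagents that add atoms: formaldehyde C=O
Why: Lanthanide-triflate-catalysed Mukaiyama aldol reaction with aqueous formaldehyde (hydroxymethylation of a silyl enol ether), which also forms quaternary centres. The enol ether is regiodefined by the cycloaddition, and formaldehyde should add to the β face of C10, anti to the adjacent C6 arm and away from the α-oriented C19, so the incoming carbon becomes C9 and the resident one C20.

Step 10
Reactants: 12 hydroxymethyl ketone
Product: 13 keto aldehyde (C9 formyl β, C20 CH2OTBS α, C1 ketone)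
Conditions: Dess–Martin periodinane, NaHCO3, CH2Cl2, 0 °C to rt
Reagents that add atoms: none
Why: Dess–Martin oxidation of a neopentyl primary alcohol under buffered conditions; C10 bears no hydrogen, so the β-keto aldehyde cannot epimerise, and it is used at once to avoid deformylation.

Step 11
Reactants: 13 keto aldehyde; 14 diallyl malonate
Product: 15 diallyl alkylidene malonate (C9=C8 bearing two allyl esters, C20 CH2OTBS)
Conditions: TiCl4, pyridine, THF, 0 °C to rt
Reagents that add atoms: none
Why: Knoevenagel condensation in its TiCl4/pyridine variant, which suits hindered non-enolisable aldehydes; chelation of the β-keto aldehyde activates the formyl group, and the tertiary amine avoids the retro-Claisen cleavage that secondary amines can cause.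

Step 12
Reactants: 15 diallyl alkylidene malonate
Product: 17 spiro alkylidene lactone, allyl 10-(acetoxymethyl)-11-{[(tert-butyldiphenylsilyl)oxy]methyl}-10-methyl-3,7-dioxo-2-oxaspiro[5.5]undec-4-ene-4-carboxylate (ring A configuration as in 13), via hydroxy diester 16 (not isolated)
Conditions: AcOH/THF/H2O (3:1:1), rt; then PPTS (cat.), PhMe, 60 °C
Reagents that add atoms: none
Why: Mild aqueous acid removes the primary TBS ether selectively over TBDPS; the liberated O20 is held cis to one of the geminal esters across C8=C9, so acid-catalysed six-membered lactonisation with loss of allyl alcohol should follow readily. O6 stays protected, which prevents oxa-Michael closure onto C9.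

Step 13
Reactants: 17 spiro alkylidene lactone; 18 buta-1,3-diene
Product: 19 cycloadduct, cis-fused lactone cyclohexene with quaternary C8 (CO2allyl), C12=C13, C1 ketone; H9 and C15 cis, C11 and C14 on the lactone face that looks toward C1
Conditions: 18 (15 equiv), SnCl4 (1.1 equiv), CH2Cl2, −78 to −20 °C, sealed vessel
Reagents that add atoms: none
Why: SnCl4 chelates the lactone and ester carbonyls on C8 and lowers the LUMO of the C8=C9 alkene; butadiene then adds in a concerted, asynchronous, suprafacial [4+2] cycloaddition in which the bond to the β-carbon C9 is the more advanced. The closest known reaction type is the Lewis-acid-mediated cycloaddition of butadiene to 2-alkoxycarbonyl-2-cycloalkenones and 3-alkoxycarbonyl-5,6-dihydropyran-2-ones, which tolerates a quaternary carbon next to the β-position. Ring C is closed by intermolecular [4+2] annulation, both new bonds (C9–C11 and C8–C14) forming on the same face of the lactone. Because C7 and C10 are already tied together in the lactone and the addition is suprafacial, C15 and H9 must emerge cis, which is the cis lactone/ring C fusion of the target and places C15 where it can later bridge to C13. The absolute sense at C8 and C9 is controlled by the spiro centre C10: the lactone lies roughly perpendicular to ring A, one alkene face looks toward the flat C1 carbonyl and the other toward C5 with its silyloxymethyl arm and the C4 substituents behind it, so the diene should enter from the C1 side in either chair of ring A. The step therefore needs facial selectivity only; regiochemistry is moot for the symmetrical diene, endo/exo has no consequence, and the allyl ester alkene and the ketone are not dienophilic here. The double activation is what permits reaction at the neopentyl-type C9, and the low temperature keeps the Lewis acid from oligomerising the diene.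

Step 14
Reactants: 19 cycloadduct
Product: 20 the 1α-alcohol (equatorial, cis to C20)
Conditions: NaBH4, CeCl3·7H2O, MeOH/THF, −40 °C; AcOH quench
Reagents that add atoms: none
Why: Luche-type borohydride reduction. Ring A of 19 is locked in the chair with C20 axial, so hydride enters C1 along the axial β trajectory (only H3 and H5 are syn-axial, and the equatorial path is blocked by axial C20) and gives the equatorial 1α-alcohol. The 2,2-disubstituted lactone/ester is not reduced at this temperature, and the product is acetylated at once to forestall transfer of the lactone to O1.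

Step 15
Reactants: 20 1α-alcohol
Product: 21 the 1α-acetate
Conditions: Ac2O, Et3N, DMAP, CH2Cl2, rt
Reagents that add atoms: acetic anhydride CC(=O)OC(C)=O
Why: DMAP-catalysed acetylation of the hindered equatorial alcohol installs the second acetate and removes the nucleophile that could open the lactone.

Step 16
Reactants: 21 1α-acetate allyl ester
Product: 22 the C15 carboxylic acid
Conditions: Pd(PPh3)4 (5 mol%), morpholine, THF, rt; dilute acid work-up
Reagents that add atoms: none
Why: Zerovalent-palladium-catalysed deallylation (π-allyl formation and capture by morpholine) frees the acid under neutral conditions that spare acetates, lactone and silyl ether; the malonic-type acid is kept cold to avoid decarboxylation.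

Step 17
Reactants: 22 C15 carboxylic acid
Product: 24 the C15 aldehyde (formyl on C8), via acid chloride 23 (not isolated)
Conditions: (COCl)2, DMF (cat.), CH2Cl2, 0 °C to rt; evaporate; LiAlH(OtBu)3 (1.1 equiv), THF, −78 °C
Reagents that add atoms: oxalyl chloride ClC(=O)C(Cl)=O (chlorine of 23 only)
Why: The non-enolisable acid is converted into its chloride and reduced by the hindered hydride LiAlH(OtBu)3, which stops at the aldehyde and does not touch lactone or acetates at −78 °C.

Step 18
Reactants: 24 C15 aldehyde
Product: 25 propargylic alcohol (C15 carbinol bearing C16≡C17H, C15 epimers)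
Conditions: HC≡CMgBr (1.5 equiv), THF, −78 to −40 °C
Reagents that add atoms: ethynylmagnesium bromide C#C[Mg]Br
Why: Alkynyl Grignard addition to the aldehyde, which is far more electrophilic than the esters at low temperature; the configuration at C15 is irrelevant because C15 is oxidised in step 20.

Step 19
Reactants: 25 propargylic alcohol
Product: 27 bicyclo[3.2.1]octane allylic alcohol (C13–C16 bond, C16=C17 exo-methylene, C15 carbinol), via vinylstannane 26 (not isolated)
Conditions: Bu3SnH (1.5 equiv), AIBN (0.2 equiv), PhH, 80 °C, 0.05 M; then TsOH·H2O, CH2Cl2, 0 °C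
Reagents that add atoms: tributyltin hydride CCCC[SnH](CCCC)CCCC (tin of 26 only)
Why: Tin-hydride-mediated radical enyne cyclisation: the stannyl radical adds to the alkyne terminus C17, the vinyl radical at C16 closes 5-exo-trig onto C13 of the ring C alkene, and the C12 radical is reduced. Because the two-atom tether is anchored on C8, C16 can reach only the face of C13 syn to C15, which sets C13; acid then replaces tin by hydrogen on the exocyclic alkene. The stated tin hydride concentration is meant to trap the C12 radical before any homoallyl rearrangement.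

Step 20
Reactants: 27 allylic alcohol
Product: 28 exo-methylene ketone, the C6 TBDPS ether of the target
Conditions: Dess–Martin periodinane, NaHCO3, CH2Cl2, rt
Reagents that add atoms: none
Why: Dess–Martin oxidation of the allylic alcohol gives the enone under neutral, non-nucleophilic conditions and converges the C15 epimers.

Step 21
Reactants: 28 exo-methylene ketone TBDPS ether
Product: 29 the target, CNP0105570.2
Conditions: HF·pyridine, pyridine/THF, 0 °C to rt
Reagents that add atoms: none
Why: Buffered fluoride cleaves the primary TBDPS ether without base, so the acetates, the lactone and the enone survive and no acetyl migration toward O6 is provoked.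

## Compound list

1 | but-2-yne-1,4-diol | OCC#CCO | starting material
2 | (E)-2-(tributylstannyl)but-2-ene-1,4-diol | OC/C=C(\CO)[Sn](CCCC)(CCCC)CCCC | intermediate
3 | (E)-4-[(tert-butyldiphenylsilyl)oxy]-2-(tributylstannyl)but-2-en-1-ol | CC(C)(C)[Si](c1ccccc1)(c1ccccc1)OC/C=C(\CO)[Sn](CCCC)(CCCC)CCCC | intermediate
4 | (E)-1-[(tert-butyldimethylsilyl)oxy]-4-[(tert-butyldiphenylsilyl)oxy]-2-(tributylstannyl)but-2-ene | CC(C)(C)[Si](c1ccccc1)(c1ccccc1)OC/C=C(\CO[Si](C)(C)C(C)(C)C)[Sn](CCCC)(CCCC)CCCC | intermediate
5 | acetyl chloride | CC(Cl)=O | starting material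
6 | (E)-3-{[(tert-butyldimethylsilyl)oxy]methyl}-5-[(tert-butyldiphenylsilyl)oxy]pent-3-en-2-one | CC(C)(C)[Si](c1ccccc1)(c1ccccc1)OC/C=C(\CO[Si](C)(C)C(C)(C)C)C(C)=O | intermediate
7 | (E)-2-[(tert-butyldimethylsilyl)oxy]-3-{[(tert-butyldimethylsilyl)oxy]methyl}-5-[(tert-butyldiphenylsilyl)oxy]penta-1,3-diene | CC(C)(C)[Si](c1ccccc1)(c1ccccc1)OC/C=C(\CO[Si](C)(C)C(C)(C)C)C(=C)O[Si](C)(C)C(C)(C)C | intermediate
8 | methacrolein (2-methylprop-2-enal) | CC(=C)C=O | starting material
9 | ring A cycloadduct aldehyde (C19 formyl and C6 arm cis, α; methyl β; C1=C10 silyl enol ether) | C1(CO[Si](C)(C)C(C)(C)C)=C(O[Si](C)(C)C(C)(C)C)CC[C@@](C)(C=O)[C@H]1CO[Si](c1ccccc1)(c1ccccc1)C(C)(C)C | intermediate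
10 | ring A primary alcohol (C19 hydroxymethyl) | C1(CO[Si](C)(C)C(C)(C)C)=C(O[Si](C)(C)C(C)(C)C)CC[C@@](C)(CO)[C@H]1CO[Si](c1ccccc1)(c1ccccc1)C(C)(C)C | intermediate
11 | ring A C19 acetate silyl enol ether | C1(CO[Si](C)(C)C(C)(C)C)=C(O[Si](C)(C)C(C)(C)C)CC[C@@](C)(COC(C)=O)[C@H]1CO[Si](c1ccccc1)(c1ccccc1)C(C)(C)C | intermediate
12 | hydroxymethyl ketone (C9 CH2OH β, C20 CH2OTBS α, C1 ketone) | OC[C@]1(CO[Si](C)(C)C(C)(C)C)C(=O)CC[C@@](C)(COC(C)=O)[C@H]1CO[Si](c1ccccc1)(c1ccccc1)C(C)(C)C | intermediate
13 | keto aldehyde (C9 formyl β, C20 CH2OTBS α) | O=C[C@]1(CO[Si](C)(C)C(C)(C)C)C(=O)CC[C@@](C)(COC(C)=O)[C@H]1CO[Si](c1ccccc1)(c1ccccc1)C(C)(C)C | intermediate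
14 | diallyl malonate | C=CCOC(=O)CC(=O)OCC=C | starting material
15 | diallyl alkylidene malonate (C20 CH2OTBS) | C=CCOC(=O)C(C(=O)OCC=C)=C[C@]1(CO[Si](C)(C)C(C)(C)C)C(=O)CC[C@@](C)(COC(C)=O)[C@H]1CO[Si](c1ccccc1)(c1ccccc1)C(C)(C)C | intermediate
16 | hydroxy diester (C20 CH2OH), not isolated | C=CCOC(=O)C(C(=O)OCC=C)=C[C@]1(CO)C(=O)CC[C@@](C)(COC(C)=O)[C@H]1CO[Si](c1ccccc1)(c1ccccc1)C(C)(C)C | intermediate
17 | spiro alkylidene lactone allyl ester (C15 as allyl ester, C1 ketone) | C=CCOC(=O)C1=C[C@]2(COC1=O)C(=O)CC[C@@](C)(COC(C)=O)[C@H]2CO[Si](c1ccccc1)(c1ccccc1)C(C)(C)C | intermediate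
18 | buta-1,3-diene | C=CC=C | starting material
19 | cycloadduct: cis-fused lactone cyclohexene, quaternary C8, C1 ketone | C=CCOC(=O)[C@]23CC=CC[C@H]2[C@]1(COC3=O)C(=O)CC[C@@](C)(COC(C)=O)[C@H]1CO[Si](c1ccccc1)(c1ccccc1)C(C)(C)C | intermediate
20 | 1α-alcohol | C=CCOC(=O)[C@]23CC=CC[C@H]2[C@]1(COC3=O)[C@@H](O)CC[C@@](C)(COC(C)=O)[C@H]1CO[Si](c1ccccc1)(c1ccccc1)C(C)(C)C | intermediate
21 | 1α-acetate allyl ester | C=CCOC(=O)[C@]23CC=CC[C@H]2[C@]1(COC3=O)[C@@H](OC(C)=O)CC[C@@](C)(COC(C)=O)[C@H]1CO[Si](c1ccccc1)(c1ccccc1)C(C)(C)C | intermediate
22 | C15 carboxylic acid | OC(=O)[C@]23CC=CC[C@H]2[C@]1(COC3=O)[C@@H](OC(C)=O)CC[C@@](C)(COC(C)=O)[C@H]1CO[Si](c1ccccc1)(c1ccccc1)C(C)(C)C | intermediate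
23 | C15 acid chloride, not isolated | ClC(=O)[C@]23CC=CC[C@H]2[C@]1(COC3=O)[C@@H](OC(C)=O)CC[C@@](C)(COC(C)=O)[C@H]1CO[Si](c1ccccc1)(c1ccccc1)C(C)(C)C | intermediate
24 | C15 aldehyde | O=C[C@]23CC=CC[C@H]2[C@]1(COC3=O)[C@@H](OC(C)=O)CC[C@@](C)(COC(C)=O)[C@H]1CO[Si](c1ccccc1)(c1ccccc1)C(C)(C)C | intermediate
25 | propargylic alcohol (C15 epimers) | C#CC(O)[C@]23CC=CC[C@H]2[C@]1(COC3=O)[C@@H](OC(C)=O)CC[C@@](C)(COC(C)=O)[C@H]1CO[Si](c1ccccc1)(c1ccccc1)C(C)(C)C | intermediate
26 | exocyclic vinylstannane (C17 SnBu3, C15 epimers), not isolated | CCCC[Sn](CCCC)(CCCC)C=C1C(O)[C@]23C[C@H]1CC[C@H]2[C@]1(COC3=O)[C@@H](OC(C)=O)CC[C@@](C)(COC(C)=O)[C@H]1CO[Si](c1ccccc1)(c1ccccc1)C(C)(C)C | intermediate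
27 | bicyclo[3.2.1]octane allylic alcohol (C15 epimers) | C=C1C(O)[C@]23C[C@H]1CC[C@H]2[C@]1(COC3=O)[C@@H](OC(C)=O)CC[C@@](C)(COC(C)=O)[C@H]1CO[Si](c1ccccc1)(c1ccccc1)C(C)(C)C | intermediate
28 | exo-methylene ketone, C6 TBDPS ether of the target | C=C1C(=O)[C@]23C[C@H]1CC[C@H]2[C@]1(COC3=O)[C@@H](OC(C)=O)CC[C@@](C)(COC(C)=O)[C@H]1CO[Si](c1ccccc1)(c1ccccc1)C(C)(C)C | intermediate
29 | CNP0105570.2 | C=C1C(=O)[C@]23C[C@H]1CC[C@H]2[C@]1(COC3=O)[C@@H](OC(C)=O)CC[C@@](C)(COC(C)=O)[C@H]1CO | target

## Step count and risks

Total: 21 steps. Longest linear sequence: 21 steps from but-2-yne-1,4-diol (1); compounds 5, 8, 14 and 18 are commercial and enter directly.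

**Step 13 (key step).** The likely failure is that cycloaddition at the neopentyl-type C9 is slower than Lewis-acid-induced oligomerisation of butadiene, and that warming to force it erodes the facial selectivity. The fallback sets out from 17 and uses the far more nucleophilic 2-(trimethylsilyloxy)buta-1,3-diene with ZnBr2 or heat alone. It forms the same C9–C11 and C8–C14 bonds, with the terminus next to the silyloxy carbon attacking C9, and gives the silyl enol ether cycloadduct F1 with the enol ether at C12=C13. Fluoride-mediated triflation (CsF, PhNTf2) gives the enol triflate F2. Luche reduction at C1 gives the triflate alcohol F3, and acetylation gives the triflate acetate F4. Pd(OAc)2/PPh3 with HCO2H and Bu3N then reduces the C12–OTf bond to C–H and cleaves the allyl ester in the same flask, returning to the route at acid 22.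

**Step 19.** The likely failures are reduction of the vinyl radical before it reaches C13 (simple hydrostannylation of the alkyne) and, at low tin hydride concentration, homoallyl rearrangement of the C12 radical toward a bicyclo[2.2.2]octane. The fallback sets out from acid 22 through its chloride 23 and closes ring D with a carbenoid. Diazomethane gives the diazoketone F5, Rh2(OAc)4 gives the cyclopropyl ketone F6 by addition to C12=C13, and SmI2 in THF/MeOH opens the C12–C16 bond to the bicyclo[3.2.1]octan-15-one F7. α-Methylenation with bis(dimethylamino)methane and Ac2O returns to the route at 28. The direction of the cyclopropane cleavage is the point to verify in this sequence.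

**Step 9.** The likely failures are that the hindered tetrasubstituted TBS enol ether hydrolyses faster than it adds to formaldehyde, and that attack on C10 is not fully β-selective. The fallback sets out from 11 and alkylates the enol ether with benzyl chloromethyl ether and TiCl4 at −78 °C, a much stronger electrophile, to give the benzyloxymethyl ketone F8. Hydrogenolysis (H2, Pd/C) returns to the route at 12.

**Step 6.** The likely failures are Mukaiyama–Michael addition or desilylation of the electron-rich diene by the cationic Lewis acid, and incomplete enantio- or endo-selectivity with this trisubstituted diene. The fallback sets out from 7 and 8 and runs the cycloaddition with MeAlCl2 to give the racemic cycloadduct F9, which is reduced to the racemic alcohol F10. Esterification with (S)-2-methoxy-2-phenylacetic acid (DCC, DMAP) gives diastereomeric esters; these are separated, and the ester of the required series F11 is cleaved with K2CO3 in MeOH, returning to the route at 10.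

**Step 11.** The likely failures are slow condensation at the neopentyl aldehyde, with deformylation of the β-keto aldehyde or loss of the TBS ether competing. The fallback sets out from 13 and reverses the order of events. AcOH/THF/H2O removes the TBS group to give the hydroxy keto aldehyde F12, and allyl hydrogen malonate with DCC acylates O20 to give the malonate ester F13. Et3N or TiCl4/pyridine then closes the ring by intramolecular Knoevenagel condensation, returning to the route at 17.

## Further compounds

F1 | step 13 | silyl enol ether cycloadduct (C12 OSiMe3, C12=C13, C1 ketone) | C=CCOC(=O)[C@]23CC=C(O[Si](C)(C)C)C[C@H]2[C@]1(COC3=O)C(=O)CC[C@@](C)(COC(C)=O)[C@H]1CO[Si](c1ccccc1)(c1ccccc1)C(C)(C)C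
F2 | step 13 | enol triflate (C12 OTf, C1 ketone) | C=CCOC(=O)[C@]23CC=C(OS(=O)(=O)C(F)(F)F)C[C@H]2[C@]1(COC3=O)C(=O)CC[C@@](C)(COC(C)=O)[C@H]1CO[Si](c1ccccc1)(c1ccccc1)C(C)(C)C
F3 | step 13 | triflate alcohol (1α-OH) | C=CCOC(=O)[C@]23CC=C(OS(=O)(=O)C(F)(F)F)C[C@H]2[C@]1(COC3=O)[C@@H](O)CC[C@@](C)(COC(C)=O)[C@H]1CO[Si](c1ccccc1)(c1ccccc1)C(C)(C)C
F4 | step 13 | triflate acetate (1α-OAc) | C=CCOC(=O)[C@]23CC=C(OS(=O)(=O)C(F)(F)F)C[C@H]2[C@]1(COC3=O)[C@@H](OC(C)=O)CC[C@@](C)(COC(C)=O)[C@H]1CO[Si](c1ccccc1)(c1ccccc1)C(C)(C)C
F5 | step 19 | diazoketone (C15 ketone, C16 diazo) | [N-]=[N+]=CC(=O)[C@]23CC=CC[C@H]2[C@]1(COC3=O)[C@@H](OC(C)=O)CC[C@@](C)(COC(C)=O)[C@H]1CO[Si](c1ccccc1)(c1ccccc1)C(C)(C)C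
F6 | step 19 | cyclopropyl ketone (C12/C13/C16 cyclopropane) | [C@H]14C(=O)[C@]23C[C@H]1[C@H]4C[C@H]2[C@]1(COC3=O)[C@@H](OC(C)=O)CC[C@@](C)(COC(C)=O)[C@H]1CO[Si](c1ccccc1)(c1ccccc1)C(C)(C)C
F7 | step 19 | bicyclo[3.2.1]octan-15-one (C16 methylene) | C1C(=O)[C@]23C[C@H]1CC[C@H]2[C@]1(COC3=O)[C@@H](OC(C)=O)CC[C@@](C)(COC(C)=O)[C@H]1CO[Si](c1ccccc1)(c1ccccc1)C(C)(C)C
F8 | step 9 | benzyloxymethyl ketone (C9 CH2OBn β) | c1ccccc1COC[C@]1(CO[Si](C)(C)C(C)(C)C)C(=O)CC[C@@](C)(COC(C)=O)[C@H]1CO[Si](c1ccccc1)(c1ccccc1)C(C)(C)C
F9 | step 6 | racemic cycloadduct aldehyde (racemate of 9, relative configuration shown) | C1(CO[Si](C)(C)C(C)(C)C)=C(O[Si](C)(C)C(C)(C)C)CC[C@@](C)(C=O)[C@H]1CO[Si](c1ccccc1)(c1ccccc1)C(C)(C)C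
F10 | step 6 | racemic primary alcohol (racemate of 10, relative configuration shown) | C1(CO[Si](C)(C)C(C)(C)C)=C(O[Si](C)(C)C(C)(C)C)CC[C@@](C)(CO)[C@H]1CO[Si](c1ccccc1)(c1ccccc1)C(C)(C)C
F11 | step 6 | (S)-2-methoxy-2-phenylacetate of 10 | C1(CO[Si](C)(C)C(C)(C)C)=C(O[Si](C)(C)C(C)(C)C)CC[C@@](C)(COC(=O)[C@@H](OC)c2ccccc2)[C@H]1CO[Si](c1ccccc1)(c1ccccc1)C(C)(C)C
F12 | step 11 | hydroxy keto aldehyde (C20 CH2OH, C9 formyl) | O=C[C@]1(CO)C(=O)CC[C@@](C)(COC(C)=O)[C@H]1CO[Si](c1ccccc1)(c1ccccc1)C(C)(C)C
F13 | step 11 | allyl malonate ester of O20 (C9 formyl) | O=C[C@]1(COC(=O)CC(=O)OCC=C)C(=O)CC[C@@](C)(COC(C)=O)[C@H]1CO[Si](c1ccccc1)(c1ccccc1)C(C)(C)C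
A1 | alternative 1 | bicyclo[3.2.1]octane lactone with exocyclic C16=C17 and C15 methylene | C=C1C[C@]23C[C@H]1CC[C@H]2[C@]1(COC3=O)[C@@H](O[Si](C)(C)C(C)(C)C)CC[C@@](C)(CO[Si](C)(C)C(C)(C)C)[C@H]1COCc1ccc(OC)cc1
A2 | alternative 1 | cis-fused lactone (C8–H) bearing a 3-(methoxycarbonyloxy)prop-1-en-2-yl group on C13 | C=C(COC(=O)OC)[C@@H]1CC[C@H]2[C@]3(COC(=O)[C@H]2C1)[C@@H](O[Si](C)(C)C(C)(C)C)CC[C@@](C)(CO[Si](C)(C)C(C)(C)C)[C@H]3COCc1ccc(OC)cc1
A3 | alternative 2 | cyclopropyl ketone (tricyclo[3.2.1.0(2,7)]octanone core) | [C@H]14C(=O)[C@]23C[C@H]1[C@H]4C[C@H]2[C@]1(COC3=O)[C@@H](OC(C)=O)CC[C@@](C)(COC(C)=O)[C@H]1CO[Si](C)(C)C(C)(C)C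
A4 | alternative 2 | diazoketone with the C6 TBS ether | [N-]=[N+]=CC(=O)[C@]23CC=CC[C@H]2[C@]1(COC3=O)[C@@H](OC(C)=O)CC[C@@](C)(COC(C)=O)[C@H]1CO[Si](C)(C)C(C)(C)C
A5 | alternative 3 | ring A cycloadduct: C1 silyl enol ether, C10 ester, C4/C5 anhydride | COC(=O)[C@H]1C(O[Si](C)(C)C(C)(C)C)=CC[C@@]2(C)C(=O)OC(=O)[C@@H]12
A6 | alternative 3 | methyl (Z)-3-[(tert-butyldimethylsilyl)oxy]penta-2,4-dienoate | COC(=O)/C=C(\O[Si](C)(C)C(C)(C)C)C=C
A7 | alternative 3 | citraconic anhydride | CC1=CC(=O)OC1=O
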